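**Retrosynthetic overview**

1. The strategy rests on C1: this CHOH carbon lies β to the C3 ketone and α to the fully substituted C10, so C1–C2 is an aldol bond. Cutting it opens the ten-membered carbocycle (C1–C10) to a C2 bromomethyl Z-enone and a non-enolisable C1 aldehyde, closed forward by SmI2. The C10 oxygen is carried as a p-methoxybenzyl ether so that samarium can chelate it and set C1.
2. Ring order: the ten-membered ring first, then the cis-fused α-methylene γ-lactone (O–C6, C7, C11, C12) by oxidising the C12 alcohol onto the C6 hydroxyl; the C10 ether is cleaved last.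
3. C5–C6: Nozaki–Hiyama–Kishi coupling of a Z-iodide (C2–C5, C15) with the C6 aldehyde, oxidation to the C6 enone, and hydroxyl-directed syn reduction from C8.
4. C7–C8: Sharpless epoxidation of the E-allylic alcohol C6–C7=C8, then opening at C7 by a 2-(silyloxymethyl)vinyl copper reagent (C11–C13).
5. C10 comes from (R)-2-methylglycidol (C1, C9, C10, C14), extended by vinyl Grignard (C8) and cross-metathesis with methyl acrylate (C6, C7).

Key step: step 24

Remark: germacrane numbering is used throughout (ring C1–C10, C11(=C13)–C12 on C7, C14 on C10, C15 on C4); open-chain compounds lacking the C1–C2 bond are named as 1,2-secogermacranes.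
Remark: (S)-but-3-yn-2-ol is used as one enantiomer only to keep intermediates single diastereomers; its C3 centre is erased in step 21.

**Route**

Step 1
Reactants: 1 (R)-2-methylglycidol; 2 vinylmagnesium bromide
Product: 3 (S)-2-methylpent-4-ene-1,2-diol
Conditions: CH2=CHMgBr (3 equiv), CuI (10 mol%), THF, −30 to 0 °C; aq. NH4Cl
Reagents that add atoms: none
Why: Copper-catalysed Grignard opening (SN2) of the 2,2-disubstituted epoxide at its CH2 carbon leaves the quaternary C10 centre of the chiral-pool epoxide untouched.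

Step 2
Reactants: 3 (S)-diol
Product: 4 (4S)-4-allyl-2-(4-methoxyphenyl)-4-methyl-1,3-dioxolane (epimers at C2)
Conditions: 4-MeOC6H4CH(OMe)2, PPTS (cat.), CH2Cl2, rt
Reagents that add atoms: 4-methoxybenzaldehyde dimethyl acetal, COC(OC)c1ccc(OC)cc1
Why: Acid-catalysed transacetalisation should give the five-membered p-methoxybenzylidene acetal of the primary/tertiary 1,2-diol; the acetal centre is erased in step 3.

Step 3
Reactants: 4 p-methoxybenzylidene acetal
Product: 5 (S)-2-(4-methoxybenzyloxy)-2-methylpent-4-en-1-ol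
Conditions: iBu2AlH (3 equiv), CH2Cl2, −78 to 0 °C; Rochelle salt
Reagents that add atoms: none
Why: Reductive acetal opening, in which iBu2AlH complexes the less hindered primary oxygen and so should leave the p-methoxybenzyl group on the tertiary C10 oxygen.

Step 4
Reactants: 5 primary alcohol
Product: 6 (S)-triethyl{[2-(4-methoxybenzyloxy)-2-methylpent-4-en-1-yl]oxy}silane
Conditions: Et3SiCl, imidazole, CH2Cl2, 0 °C
Reagents that add atoms: chlorotriethylsilane, CC[Si](Cl)(CC)CC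
Why: Routine silylation of the primary C1 alcohol.

Step 5
Reactants: 6 terminal alkene; 7 methyl acrylate
Product: 8 methyl (S,E)-5-(4-methoxybenzyloxy)-5-methyl-6-(triethylsilyloxy)hex-2-enoate
Conditions: second-generation Grubbs catalyst (5 mol%), 7 (4 equiv), CH2Cl2, 40 °C
Reagents that add atoms: none
Why: Olefin cross-metathesis of a terminal alkene with an acrylate is reliably E-selective and brings in C6 and C7.

Step 6
Reactants: 8 enoate
Product: 9 (S,E)-5-(4-methoxybenzyloxy)-5-methyl-6-(triethylsilyloxy)hex-2-en-1-ol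
Conditions: iBu2AlH (2.2 equiv), CH2Cl2, −78 °C
Reagents that add atoms: none
Why: 1,2-Reduction of the enoate to the allylic alcohol at low temperature, where the benzyl and silyl ethers are inert.

Step 7
Reactants: 9 E-allylic alcohol
Product: 10 {(2R,3R)-3-[(S)-2-(4-methoxybenzyloxy)-2-methyl-3-(triethylsilyloxy)propyl]oxiran-2-yl}methanol
Conditions: Ti(OiPr)4 (10 mol%), D-(−)-diethyl tartrate (12 mol%), t-BuOOH, 4 Å MS, CH2Cl2, −20 °C
Reagents that add atoms: tert-butyl hydroperoxide, CC(C)(C)OO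
Why: Sharpless asymmetric epoxidation, in which D-(−)-tartrate directs oxygen to the face giving the (2R,3R)-epoxy alcohol, so C8 (and C7 before its inversion) is set by the reagent and not by the remote C10.

Step 8
Reactants: 11 2-bromoprop-2-en-1-ol
Product: 12 (2-bromoallyloxy)(tert-butyl)dimethylsilane
Conditions: t-BuMe2SiCl, imidazole, CH2Cl2, rt
Reagents that add atoms: tert-butylchlorodimethylsilane, CC(C)(C)[Si](C)(C)Cl
Why: Routine silylation of the primary allylic alcohol.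

Step 9
Reactants: 10 (2R,3R)-epoxy alcohol; 12 2-bromoallyl silyl ether
Product: 14 (2S,3R,5S)-2-[3-(tert-butyldimethylsilyloxy)prop-1-en-2-yl]-5-(4-methoxybenzyloxy)-5-methyl-6-(triethylsilyloxy)hexane-1,3-diol, via alkenylmagnesium bromide 13 (not isolated)
Conditions: 12, Mg, THF, 40 °C; then CuI (20 mol%), 10, THF, −40 to −10 °C; aq. NH4Cl
Reagents that add atoms: none
Why: Copper-catalysed, alkoxide-directed SN2 opening of the trans-2,3-epoxy alcohol at C-2 (C7) with inversion, C8 being shielded by the neopentyl-type C9–C10 unit, should give the C7/C8 anti pair and attach C11–C13.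

Step 10
Reactants: 14 1,3-diol
Product: 15 (2R,3R,5S)-2-[3-(tert-butyldimethylsilyloxy)prop-1-en-2-yl]-3-hydroxy-5-(4-methoxybenzyloxy)-5-methyl-6-(triethylsilyloxy)hexanal
Conditions: TEMPO (10 mol%), PhI(OAc)2 (1.1 equiv), CH2Cl2, rt; used crude
Reagents that add atoms: none
Why: TEMPO/PhI(OAc)2 oxidation is selective for the primary alcohol of the 1,3-diol and runs without base, so the allylic C7 centre should not epimerise.

Step 11
Reactants: 16 (S)-but-3-yn-2-ol
Product: 18 (S,Z)-4-iodo-3-methylbut-3-en-2-ol, via cyclic alkenylmagnesium alkoxide 17 (not isolated)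
Conditions: MeMgBr (2.5 equiv), CuI (10 mol%), THF, −20 °C to rt; then I2, −78 to 0 °C
Reagents that add atoms: methylmagnesium bromide, C[Mg]Br; iodine, II
Why: Copper-catalysed anti-carbomagnesiation of the propargylic alkoxide places the methyl on C4 and magnesium on C5 in a five-membered chelate, and iodinolysis with retention gives the Z-iodide.

Step 12
Reactants: 18 Z-iodo alcohol
Product: 19 (S,Z)-triethyl[(4-iodo-3-methylbut-3-en-2-yl)oxy]silane
Conditions: Et3SiCl, imidazole, CH2Cl2, 0 °C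
Reagents that add atoms: chlorotriethylsilane, CC[Si](Cl)(CC)CC
Why: Routine silylation of the C3 alcohol.

Step 13
Reactants: 15 β-hydroxy aldehyde; 19 Z-alkenyl iodide
Product: 20 (3S,4Z,7R,8R,10S)-12-(tert-butyldimethylsilyloxy)-10-(4-methoxybenzyloxy)-1,3-bis(triethylsilyloxy)-1,2-secogermacra-4,11(13)-diene-6,8-diol (C6 epimers)
Conditions: CrCl2 (6 equiv), NiCl2 (2 mol%), DMSO, rt
Reagents that add atoms: none
Why: Nozaki–Hiyama–Kishi coupling adds the alkenylchromium species to the aldehyde under non-basic conditions with retention of the Z geometry and tolerates the free C8 hydroxyl; C6 is not controlled here and is erased in step 14.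

Step 14
Reactants: 20 C6 carbinol mixture
Product: 21 (3S,4Z,7R,8R,10S)-12-(tert-butyldimethylsilyloxy)-8-hydroxy-10-(4-methoxybenzyloxy)-1,3-bis(triethylsilyloxy)-1,2-secogermacra-4,11(13)-dien-6-one
Conditions: MnO2 (excess), CH2Cl2, rt
Reagents that add atoms: none
Why: MnO2 oxidises only the allylic C6 alcohol, under neutral conditions that should not move the C11=C13 alkene into conjugation.

Step 15
Reactants: 21 β-hydroxy enone
Product: 23 (3S,4Z,6S,7R,8R,10S)-12-(tert-butyldimethylsilyloxy)-10-(4-methoxybenzyloxy)-1,3-bis(triethylsilyloxy)-1,2-secogermacra-4,11(13)-diene-6,8-diol, via diethylboron chelate 22 (not isolated)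
Conditions: Et2BOMe, THF/MeOH (4:1), −78 °C; NaBH4; pH 7 buffer, MeOH
Reagents that add atoms: none
Why: Narasaka–Prasad reduction: in the six-membered boron chelate C9 and C11 sit equatorial and external hydride adds axially to C6, giving the 6,8-syn diol (6S) and so the anti,anti C6–C7–C8 triad.

Step 16
Reactants: 23 6,8-syn diol
Product: 24 (3S,4Z,6S,7S,8R,10S)-12-(tert-butyldimethylsilyloxy)-8,10-O-(4-methoxybenzylidene)-1,3-bis(triethylsilyloxy)-1,2-secogermacra-4,11(13)-dien-6-ol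
Conditions: DDQ (1.2 equiv), 4 Å MS, CH2Cl2, 0 °C
Reagents that add atoms: none
Why: Oxidative acetal formation: DDQ turns the C10 p-methoxybenzyl ether into an oxocarbenium ion that only the 1,3-related C8 hydroxyl can capture as a six-membered ring, which tells the two secondary alcohols apart and leaves C6–OH free.

Step 17
Reactants: 24 C6 alcohol
Product: 25 (3S,4Z,6S,7R,8R,10S)-6,12-bis(tert-butyldimethylsilyloxy)-8,10-O-(4-methoxybenzylidene)-1,3-bis(triethylsilyloxy)-1,2-secogermacra-4,11(13)-diene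
Conditions: t-BuMe2SiOTf, 2,6-lutidine, CH2Cl2, −78 °C
Reagents that add atoms: tert-butyldimethylsilyl trifluoromethanesulfonate, CC(C)(C)[Si](C)(C)OS(=O)(=O)C(F)(F)F
Why: Silylation of the hindered allylic C6 alcohol with the reactive silyl triflate under buffered conditions that keep the acetal.

Step 18
Reactants: 25 8,10-acetal
Product: 26 (3S,4Z,6S,7R,8R,10S)-6,12-bis(tert-butyldimethylsilyloxy)-10-(4-methoxybenzyloxy)-1,3-bis(triethylsilyloxy)-1,2-secogermacra-4,11(13)-dien-8-ol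
Conditions: iBu2AlH (4 equiv), CH2Cl2, −78 to 0 °C; Rochelle salt
Reagents that add atoms: none
Why: Reductive acetal opening at the less hindered C8 oxygen (O10 sits on a quaternary carbon with an axial methyl) should free the C8 alcohol and return the p-methoxybenzyl group to C10.

Step 19
Reactants: 26 C8 alcohol; 27 angelic acid
Product: 29 (3S,4Z,6S,7R,8R,10S)-6,12-bis(tert-butyldimethylsilyloxy)-10-(4-methoxybenzyloxy)-1,3-bis(triethylsilyloxy)-1,2-secogermacra-4,11(13)-dien-8-yl angelate, via mixed anhydride 28 (not isolated)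
Conditions: 27, 2,4,6-Cl3C6H2COCl, Et3N, toluene, rt; then 26, toluene, 75 °C
Reagents that add atoms: none
Why: Yamaguchi-type mixed-anhydride esterification without a nucleophilic amine catalyst acylates hindered alcohols with angelic acid without Z-to-E isomerisation to the tiglate.

Step 20
Reactants: 29 angelate
Product: 30 (3S,4Z,6S,7R,8R,10S)-6,12-bis(tert-butyldimethylsilyloxy)-1,3-dihydroxy-10-(4-methoxybenzyloxy)-1,2-secogermacra-4,11(13)-dien-8-yl angelate
Conditions: PPTS (cat.), MeOH/CH2Cl2, 0 °C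
Reagents that add atoms: none
Why: Mild acid methanolysis should remove the two triethylsilyl ethers (primary C1, secondary allylic C3) well before the tert-butyldimethylsilyl ethers.

Step 21
Reactants: 30 1,3-diol
Product: 31 (4Z,6S,7R,8R,10S)-6,12-bis(tert-butyldimethylsilyloxy)-1-hydroxy-10-(4-methoxybenzyloxy)-3-oxo-1,2-secogermacra-4,11(13)-dien-8-yl angelate
Conditions: MnO2 (excess), CH2Cl2, rt
Reagents that add atoms: none
Why: MnO2 oxidises the allylic C3 alcohol to the Z-enone under neutral conditions and leaves the saturated primary C1 alcohol.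

Step 22
Reactants: 31 methyl Z-enone
Product: 34 (4Z,6S,7R,8R,10S)-2-bromo-6,12-bis(tert-butyldimethylsilyloxy)-1-hydroxy-10-(4-methoxybenzyloxy)-3-oxo-1,2-secogermacra-4,11(13)-dien-8-yl angelate, via bis(trimethylsilyl) dienol ether 32 (not isolated), via bromoketone trimethylsilyl ether 33 (not isolated)
Conditions: Me3SiOTf (3 equiv), Et3N, CH2Cl2, −78 to 0 °C; NBS, THF, −78 °C; citric acid, MeOH, 0 °C
Reagents that add atoms: N-bromosuccinimide, O=C1CCC(=O)N1Br
Why: Soft enolisation of the methyl ketone on its methyl side gives the 2-silyloxy diene (C1–OH is silylated in passing), NBS brominates the silyl enol ether at C2, and mild acid frees the primary C1 alcohol; bromination is done before any aldehyde is present.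

Step 23
Reactants: 34 bromoketone alcohol
Product: 35 (4Z,6S,7R,8R,10S)-2-bromo-6,12-bis(tert-butyldimethylsilyloxy)-10-(4-methoxybenzyloxy)-1,3-dioxo-1,2-secogermacra-4,11(13)-dien-8-yl angelate
Conditions: Dess–Martin periodinane, NaHCO3, CH2Cl2, 0 °C to rt
Reagents that add atoms: none
Why: Dess–Martin oxidation of the primary alcohol to the non-enolisable C1 aldehyde is compatible with the α-bromo ketone.

Step 24
Reactants: 35 bromomethyl Z-enone aldehyde
Product: 37 (1S,4Z,6S,7R,8R,10S)-6,12-bis(tert-butyldimethylsilyloxy)-1-hydroxy-10-(4-methoxybenzyloxy)-3-oxogermacra-4,11(13)-dien-8-yl angelate, via samarium enolate 36 (not isolated)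
Conditions: SmI2 (2.5 equiv), THF, −78 °C, slow addition of 35 (about 2 mM final); aq. NH4Cl at −78 °C
Reagents that add atoms: none
Why: Two single-electron transfers from divalent samarium cleave the C2–Br bond and give the trivalent samarium enolate 36 regiospecifically at C2 without base, and this enolate adds to the C1 aldehyde through a six-membered samarium-bridged (Zimmerman–Traxler-type) array. The closest known reaction type is the SmI2-mediated intramolecular Reformatsky-type aldol of α-halo ketones with aldehydes, used to close eight- to fourteen-membered rings. The ten-membered carbocycle (C1–C10) closes in a 10-(enolendo)-exo-trig mode, with the metal holding both termini and the Z-alkene pre-bending the chain. The new C1 centre is set by C10: samarium also binds the C10 p-methoxybenzyl ether oxygen (Cram chelate), so C2 attacks the aldehyde face on the side of the C14 methyl with C2 anti to C9 across C1–C10, which should give the 1,10-syn pattern (1S); a bulky silyl ether at C10 would not hold this chelate and the open polar Felkin arrangement points to the other epimer, which is why the ether is carried. The step needs reduction of C–Br ahead of enone, aldehyde and angelate (−78 °C, no additive), intramolecular ahead of intermolecular addition (slow addition, high dilution) and no proton source or enolisable partner (the aldehyde has no α-hydrogen and no hydroxyl is free).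

Step 25
Reactants: 37 ten-membered aldol
Product: 38 (1S,4Z,6S,7S,8R,10S)-1,6,12-trihydroxy-10-(4-methoxybenzyloxy)-3-oxogermacra-4,11(13)-dien-8-yl angelate
Conditions: HF·pyridine, pyridine, THF, 0 °C to rt
Reagents that add atoms: none
Why: Pyridine-buffered HF·pyridine cleaves both tert-butyldimethylsilyl ethers and is mild enough for the β-hydroxy ketone, the angelate and the benzyl ether.

Step 26
Reactants: 38 triol
Product: 41 (1S,4Z,6S,7R,8R,10S)-8-angeloyloxy-1-hydroxy-10-(4-methoxybenzyloxy)-3-oxogermacra-4,11(13)-dien-12,6-olide, via enal 39 (not isolated), via lactol 40 (not isolated)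
Conditions: TEMPO (20 mol%), PhI(OAc)2 (2.5 equiv), CH2Cl2, rt
Reagents that add atoms: none
Why: TEMPO/PhI(OAc)2 oxidative lactonisation: the primary allylic C12 alcohol is oxidised first, the enal is captured by the C6 hydroxyl as a five-membered lactol and oxidised on to the cis-fused α-methylene γ-lactone, while the C10 ether keeps the C1/C10 diol from glycol cleavage.

Step 27
Reactants: 41 lactone p-methoxybenzyl ether
Product: 42 (1S,4Z,6S,7R,8R,10S)-8-angeloyloxy-1,10-dihydroxy-3-oxogermacra-4,11(13)-dien-12,6-olide (CNP0271189.1)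
Conditions: DDQ (1.5 equiv), CH2Cl2/pH 7 buffer (5:1), 0 °C to rt
Reagents that add atoms: none
Why: Oxidative cleavage of the p-methoxybenzyl ether with DDQ leaves the electron-poor alkenes alone, and the water-rich medium should hydrolyse the oxocarbenium ion before the neighbouring C1 hydroxyl can hold it as an acetal.

**Compound list**

1 | (R)-2-methylglycidol | C[C@@]1(CO)CO1 | starting material
2 | vinylmagnesium bromide | C=C[Mg]Br | starting material
3 | (S)-2-methylpent-4-ene-1,2-diol | C=CC[C@](C)(O)CO | intermediate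
4 | (4S)-4-allyl-2-(4-methoxyphenyl)-4-methyl-1,3-dioxolane (epimers at C2) | C=CC[C@@]1(C)COC(c2ccc(OC)cc2)O1 | intermediate
5 | (S)-2-(4-methoxybenzyloxy)-2-methylpent-4-en-1-ol | C=CC[C@](C)(OCc1ccc(OC)cc1)CO | intermediate
6 | (S)-triethyl{[2-(4-methoxybenzyloxy)-2-methylpent-4-en-1-yl]oxy}silane | C=CC[C@](C)(OCc1ccc(OC)cc1)CO[Si](CC)(CC)CC | intermediate
7 | methyl acrylate | C=CC(=O)OC | starting material
8 | methyl (S,E)-5-(4-methoxybenzyloxy)-5-methyl-6-(triethylsilyloxy)hex-2-enoate | COC(=O)/C=C/C[C@](C)(OCc1ccc(OC)cc1)CO[Si](CC)(CC)CC | intermediate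
9 | (S,E)-5-(4-methoxybenzyloxy)-5-methyl-6-(triethylsilyloxy)hex-2-en-1-ol | OC/C=C/C[C@](C)(OCc1ccc(OC)cc1)CO[Si](CC)(CC)CC | intermediate
10 | {(2R,3R)-3-[(S)-2-(4-methoxybenzyloxy)-2-methyl-3-(triethylsilyloxy)propyl]oxiran-2-yl}methanol | OC[C@H]1O[C@@H]1C[C@](C)(OCc2ccc(OC)cc2)CO[Si](CC)(CC)CC | intermediate
11 | 2-bromoprop-2-en-1-ol | C=C(Br)CO | starting material
12 | (2-bromoallyloxy)(tert-butyl)dimethylsilane | C=C(Br)CO[Si](C)(C)C(C)(C)C | intermediate
13 | [3-(tert-butyldimethylsilyloxy)prop-1-en-2-yl]magnesium bromide | C=C([Mg]Br)CO[Si](C)(C)C(C)(C)C | intermediate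
14 | (2S,3R,5S)-2-[3-(tert-butyldimethylsilyloxy)prop-1-en-2-yl]-5-(4-methoxybenzyloxy)-5-methyl-6-(triethylsilyloxy)hexane-1,3-diol | OC[C@H](C(=C)CO[Si](C)(C)C(C)(C)C)[C@H](O)C[C@](C)(OCc1ccc(OC)cc1)CO[Si](CC)(CC)CC | intermediate
15 | (2R,3R,5S)-2-[3-(tert-butyldimethylsilyloxy)prop-1-en-2-yl]-3-hydroxy-5-(4-methoxybenzyloxy)-5-methyl-6-(triethylsilyloxy)hexanal | O=C[C@H](C(=C)CO[Si](C)(C)C(C)(C)C)[C@H](O)C[C@](C)(OCc1ccc(OC)cc1)CO[Si](CC)(CC)CC | intermediate
16 | (S)-but-3-yn-2-ol | C[C@H](O)C#C | starting material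
17 | (5S)-4,5-dimethyl-2,5-dihydro-1,2-oxamagnesole (cyclic alkenylmagnesium alkoxide) | C[C@@H]1O[Mg]C=C1C | intermediate
18 | (S,Z)-4-iodo-3-methylbut-3-en-2-ol | C[C@H](O)/C(C)=C\I | intermediate
19 | (S,Z)-triethyl[(4-iodo-3-methylbut-3-en-2-yl)oxy]silane | C[C@H](O[Si](CC)(CC)CC)/C(C)=C\I | intermediate
20 | (3S,4Z,7R,8R,10S)-12-(tert-butyldimethylsilyloxy)-10-(4-methoxybenzyloxy)-1,3-bis(triethylsilyloxy)-1,2-secogermacra-4,11(13)-diene-6,8-diol (C6 epimers) | C[C@H](O[Si](CC)(CC)CC)/C(C)=C\C(O)[C@H](C(=C)CO[Si](C)(C)C(C)(C)C)[C@H](O)C[C@](C)(OCc1ccc(OC)cc1)CO[Si](CC)(CC)CC | intermediate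
21 | (3S,4Z,7R,8R,10S)-12-(tert-butyldimethylsilyloxy)-8-hydroxy-10-(4-methoxybenzyloxy)-1,3-bis(triethylsilyloxy)-1,2-secogermacra-4,11(13)-dien-6-one | C[C@H](O[Si](CC)(CC)CC)/C(C)=C\C(=O)[C@H](C(=C)CO[Si](C)(C)C(C)(C)C)[C@H](O)C[C@](C)(OCc1ccc(OC)cc1)CO[Si](CC)(CC)CC | intermediate
22 | 8-O-diethylboryl derivative of 21 (boron chelated by the C6 ketone) | C[C@H](O[Si](CC)(CC)CC)/C(C)=C\C(=O)[C@H](C(=C)CO[Si](C)(C)C(C)(C)C)[C@H](OB(CC)CC)C[C@](C)(OCc1ccc(OC)cc1)CO[Si](CC)(CC)CC | intermediate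
23 | (3S,4Z,6S,7R,8R,10S)-12-(tert-butyldimethylsilyloxy)-10-(4-methoxybenzyloxy)-1,3-bis(triethylsilyloxy)-1,2-secogermacra-4,11(13)-diene-6,8-diol | C[C@H](O[Si](CC)(CC)CC)/C(C)=C\[C@H](O)[C@H](C(=C)CO[Si](C)(C)C(C)(C)C)[C@H](O)C[C@](C)(OCc1ccc(OC)cc1)CO[Si](CC)(CC)CC | intermediate
24 | (3S,4Z,6S,7S,8R,10S)-12-(tert-butyldimethylsilyloxy)-8,10-O-(4-methoxybenzylidene)-1,3-bis(triethylsilyloxy)-1,2-secogermacra-4,11(13)-dien-6-ol (aryl equatorial on the 1,3-dioxane) | C[C@H](O[Si](CC)(CC)CC)/C(C)=C\[C@H](O)[C@H](C(=C)CO[Si](C)(C)C(C)(C)C)[C@H]1C[C@@](C)(CO[Si](CC)(CC)CC)O[C@@H](c2ccc(OC)cc2)O1 | intermediate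
25 | (3S,4Z,6S,7R,8R,10S)-6,12-bis(tert-butyldimethylsilyloxy)-8,10-O-(4-methoxybenzylidene)-1,3-bis(triethylsilyloxy)-1,2-secogermacra-4,11(13)-diene | C[C@H](O[Si](CC)(CC)CC)/C(C)=C\[C@H](O[Si](C)(C)C(C)(C)C)[C@H](C(=C)CO[Si](C)(C)C(C)(C)C)[C@H]1C[C@@](C)(CO[Si](CC)(CC)CC)O[C@@H](c2ccc(OC)cc2)O1 | intermediate
26 | (3S,4Z,6S,7R,8R,10S)-6,12-bis(tert-butyldimethylsilyloxy)-10-(4-methoxybenzyloxy)-1,3-bis(triethylsilyloxy)-1,2-secogermacra-4,11(13)-dien-8-ol | C[C@H](O[Si](CC)(CC)CC)/C(C)=C\[C@H](O[Si](C)(C)C(C)(C)C)[C@H](C(=C)CO[Si](C)(C)C(C)(C)C)[C@H](O)C[C@](C)(OCc1ccc(OC)cc1)CO[Si](CC)(CC)CC | intermediate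
27 | angelic acid, (Z)-2-methylbut-2-enoic acid | C/C=C(/C)C(=O)O | starting material
28 | angelic 2,4,6-trichlorobenzoic anhydride | C/C=C(/C)C(=O)OC(=O)c1c(Cl)cc(Cl)cc1Cl | intermediate
29 | (3S,4Z,6S,7R,8R,10S)-6,12-bis(tert-butyldimethylsilyloxy)-10-(4-methoxybenzyloxy)-1,3-bis(triethylsilyloxy)-1,2-secogermacra-4,11(13)-dien-8-yl angelate | C[C@H](O[Si](CC)(CC)CC)/C(C)=C\[C@H](O[Si](C)(C)C(C)(C)C)[C@H](C(=C)CO[Si](C)(C)C(C)(C)C)[C@H](OC(=O)/C(C)=C\C)C[C@](C)(OCc1ccc(OC)cc1)CO[Si](CC)(CC)CC | intermediate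
30 | (3S,4Z,6S,7R,8R,10S)-6,12-bis(tert-butyldimethylsilyloxy)-1,3-dihydroxy-10-(4-methoxybenzyloxy)-1,2-secogermacra-4,11(13)-dien-8-yl angelate | C[C@H](O)/C(C)=C\[C@H](O[Si](C)(C)C(C)(C)C)[C@H](C(=C)CO[Si](C)(C)C(C)(C)C)[C@H](OC(=O)/C(C)=C\C)C[C@](C)(OCc1ccc(OC)cc1)CO | intermediate
31 | (4Z,6S,7R,8R,10S)-6,12-bis(tert-butyldimethylsilyloxy)-1-hydroxy-10-(4-methoxybenzyloxy)-3-oxo-1,2-secogermacra-4,11(13)-dien-8-yl angelate | CC(=O)/C(C)=C\[C@H](O[Si](C)(C)C(C)(C)C)[C@H](C(=C)CO[Si](C)(C)C(C)(C)C)[C@H](OC(=O)/C(C)=C\C)C[C@](C)(OCc1ccc(OC)cc1)CO | intermediate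
32 | (4Z,6S,7R,8R,10S)-6,12-bis(tert-butyldimethylsilyloxy)-10-(4-methoxybenzyloxy)-1,3-bis(trimethylsilyloxy)-1,2-secogermacra-2,4,11(13)-trien-8-yl angelate | C=C(O[Si](C)(C)C)/C(C)=C\[C@H](O[Si](C)(C)C(C)(C)C)[C@H](C(=C)CO[Si](C)(C)C(C)(C)C)[C@H](OC(=O)/C(C)=C\C)C[C@](C)(OCc1ccc(OC)cc1)CO[Si](C)(C)C | intermediate
33 | (4Z,6S,7R,8R,10S)-2-bromo-6,12-bis(tert-butyldimethylsilyloxy)-10-(4-methoxybenzyloxy)-3-oxo-1-(trimethylsilyloxy)-1,2-secogermacra-4,11(13)-dien-8-yl angelate | BrCC(=O)/C(C)=C\[C@H](O[Si](C)(C)C(C)(C)C)[C@H](C(=C)CO[Si](C)(C)C(C)(C)C)[C@H](OC(=O)/C(C)=C\C)C[C@](C)(OCc1ccc(OC)cc1)CO[Si](C)(C)C | intermediate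
34 | (4Z,6S,7R,8R,10S)-2-bromo-6,12-bis(tert-butyldimethylsilyloxy)-1-hydroxy-10-(4-methoxybenzyloxy)-3-oxo-1,2-secogermacra-4,11(13)-dien-8-yl angelate | BrCC(=O)/C(C)=C\[C@H](O[Si](C)(C)C(C)(C)C)[C@H](C(=C)CO[Si](C)(C)C(C)(C)C)[C@H](OC(=O)/C(C)=C\C)C[C@](C)(OCc1ccc(OC)cc1)CO | intermediate
35 | (4Z,6S,7R,8R,10S)-2-bromo-6,12-bis(tert-butyldimethylsilyloxy)-10-(4-methoxybenzyloxy)-1,3-dioxo-1,2-secogermacra-4,11(13)-dien-8-yl angelate (key-step precursor) | BrCC(=O)/C(C)=C\[C@H](O[Si](C)(C)C(C)(C)C)[C@H](C(=C)CO[Si](C)(C)C(C)(C)C)[C@H](OC(=O)/C(C)=C\C)C[C@](C)(OCc1ccc(OC)cc1)C=O | intermediate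
36 | C2=C3 diiodosamarium enolate of 35 (trivalent samarium) | C=C(O[Sm](I)I)/C(C)=C\[C@H](O[Si](C)(C)C(C)(C)C)[C@H](C(=C)CO[Si](C)(C)C(C)(C)C)[C@H](OC(=O)/C(C)=C\C)C[C@](C)(OCc1ccc(OC)cc1)C=O | intermediate
37 | (1S,4Z,6S,7R,8R,10S)-6,12-bis(tert-butyldimethylsilyloxy)-1-hydroxy-10-(4-methoxybenzyloxy)-3-oxogermacra-4,11(13)-dien-8-yl angelate (key-step product) | C1C(=O)/C(C)=C\[C@H](O[Si](C)(C)C(C)(C)C)[C@H](C(=C)CO[Si](C)(C)C(C)(C)C)[C@H](OC(=O)/C(C)=C\C)C[C@](C)(OCc2ccc(OC)cc2)[C@H]1O | intermediate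
38 | (1S,4Z,6S,7S,8R,10S)-1,6,12-trihydroxy-10-(4-methoxybenzyloxy)-3-oxogermacra-4,11(13)-dien-8-yl angelate | C1C(=O)/C(C)=C\[C@H](O)[C@H](C(=C)CO)[C@H](OC(=O)/C(C)=C\C)C[C@](C)(OCc2ccc(OC)cc2)[C@H]1O | intermediate
39 | (1S,4Z,6S,7S,8R,10S)-1,6-dihydroxy-10-(4-methoxybenzyloxy)-3,12-dioxogermacra-4,11(13)-dien-8-yl angelate | C1C(=O)/C(C)=C\[C@H](O)[C@H](C(=C)C=O)[C@H](OC(=O)/C(C)=C\C)C[C@](C)(OCc2ccc(OC)cc2)[C@H]1O | intermediate
40 | (1S,4Z,6S,7R,8R,10S)-8-angeloyloxy-1,12-dihydroxy-10-(4-methoxybenzyloxy)-6,12-epoxygermacra-4,11(13)-dien-3-one (lactol; C12 epimers) | C=C1C(O)O[C@H]2/C=C(/C)C(=O)C[C@H](O)[C@@](C)(OCc3ccc(OC)cc3)C[C@@H](OC(=O)/C(C)=C\C)[C@@H]12 | intermediate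
41 | (1S,4Z,6S,7R,8R,10S)-8-angeloyloxy-1-hydroxy-10-(4-methoxybenzyloxy)-3-oxogermacra-4,11(13)-dien-12,6-olide | C=C1C(=O)O[C@H]2/C=C(/C)C(=O)C[C@H](O)[C@@](C)(OCc3ccc(OC)cc3)C[C@@H](OC(=O)/C(C)=C\C)[C@@H]12 | intermediate
42 | (1S,4Z,6S,7R,8R,10S)-8-angeloyloxy-1,10-dihydroxy-3-oxogermacra-4,11(13)-dien-12,6-olide | C=C1C(=O)O[C@H]2/C=C(/C)C(=O)C[C@H](O)[C@@](C)(O)C[C@@H](OC(=O)/C(C)=C\C)[C@@H]12 | target

**Step count**

Total: 27 steps. Longest linear sequence: 24 steps (1 to 42 through steps 1–7, 9, 10 and 13–27).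

**Steps most likely to fail**

Step 24. The samarium enolate may be protonated or add to a second molecule faster than the strained ten-membered closure, and the C1 face selection depends on the three-point chelate holding. The fallback closes the same bond without a free metal enolate. It sets out from 31: Dess–Martin oxidation should give the keto aldehyde (4Z,6S,7R,8R,10S)-6,12-bis(tert-butyldimethylsilyloxy)-10-(4-methoxybenzyloxy)-1,3-dioxo-1,2-secogermacra-4,11(13)-dien-8-yl angelate F1. Soft enolisation with Me3SiOTf/Et3N at −78 °C should give its C2=C3 trimethylsilyl enol ether F2. MgBr2·OEt2 in CH2Cl2 at high dilution would then chelate the aldehyde and C10 ether oxygens and promote an intramolecular Mukaiyama aldol, which comes back to the route at 37 after aqueous work-up.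

Step 9. The copper reagent may attack C8 as well as C7 and give a 1,2-diol regioisomer, and metallation of the 2-bromoallyl silyl ether may be accompanied by silyl migration. The fallback makes C7 the electronically preferred site. It sets out from 10: TEMPO/PhI(OAc)2 in MeCN/H2O should give the glycidic acid (2S,3R)-3-[(S)-2-(4-methoxybenzyloxy)-2-methyl-3-(triethylsilyloxy)propyl]oxirane-2-carboxylic acid F3. Opening of its carboxylate with 13/CuI, where SN2 attack α to the carboxylate is favoured, should give (2R,3R,5S)-2-[3-(tert-butyldimethylsilyloxy)prop-1-en-2-yl]-3-hydroxy-5-(4-methoxybenzyloxy)-5-methyl-6-(triethylsilyloxy)hexanoic acid F4. LiAlH4 reduction of the acid comes back to the route at 14.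

Step 26. The C6 hydroxyl freed in step 25 lies cis to the C3 ketone across the Z-alkene and may close to a hemiketal and dehydrate to a furan, and the secondary alcohols may be oxidised in competition with C12. The fallback oxidises C12 before C6 is unmasked. It sets out from 37: pyridine-buffered HF·pyridine at 0 °C should remove only the primary allylic silyl ether, giving (1S,4Z,6S,7R,8R,10S)-6-(tert-butyldimethylsilyloxy)-1,12-dihydroxy-10-(4-methoxybenzyloxy)-3-oxogermacra-4,11(13)-dien-8-yl angelate F5. MnO2 should give the 12-al F6, and NaClO2/NaH2PO4/2-methyl-2-butene the 12-oic acid F7. HF·pyridine then removes the C6 silyl ether and the γ-hydroxy acid should lactonise, which comes back to the route at 41.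

**Further compounds**

F1 | step 24 | (4Z,6S,7R,8R,10S)-6,12-bis(tert-butyldimethylsilyloxy)-10-(4-methoxybenzyloxy)-1,3-dioxo-1,2-secogermacra-4,11(13)-dien-8-yl angelate | CC(=O)/C(C)=C\[C@H](O[Si](C)(C)C(C)(C)C)[C@H](C(=C)CO[Si](C)(C)C(C)(C)C)[C@H](OC(=O)/C(C)=C\C)C[C@](C)(OCc1ccc(OC)cc1)C=O
F2 | step 24 | (4Z,6S,7R,8R,10S)-6,12-bis(tert-butyldimethylsilyloxy)-10-(4-methoxybenzyloxy)-1-oxo-3-(trimethylsilyloxy)-1,2-secogermacra-2,4,11(13)-trien-8-yl angelate | C=C(O[Si](C)(C)C)/C(C)=C\[C@H](O[Si](C)(C)C(C)(C)C)[C@H](C(=C)CO[Si](C)(C)C(C)(C)C)[C@H](OC(=O)/C(C)=C\C)C[C@](C)(OCc1ccc(OC)cc1)C=O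
F3 | step 9 | (2S,3R)-3-[(S)-2-(4-methoxybenzyloxy)-2-methyl-3-(triethylsilyloxy)propyl]oxirane-2-carboxylic acid | OC(=O)[C@H]1O[C@@H]1C[C@](C)(OCc2ccc(OC)cc2)CO[Si](CC)(CC)CC
F4 | step 9 | (2R,3R,5S)-2-[3-(tert-butyldimethylsilyloxy)prop-1-en-2-yl]-3-hydroxy-5-(4-methoxybenzyloxy)-5-methyl-6-(triethylsilyloxy)hexanoic acid | OC(=O)[C@H](C(=C)CO[Si](C)(C)C(C)(C)C)[C@H](O)C[C@](C)(OCc1ccc(OC)cc1)CO[Si](CC)(CC)CC
F5 | step 26 | (1S,4Z,6S,7R,8R,10S)-6-(tert-butyldimethylsilyloxy)-1,12-dihydroxy-10-(4-methoxybenzyloxy)-3-oxogermacra-4,11(13)-dien-8-yl angelate | C1C(=O)/C(C)=C\[C@H](O[Si](C)(C)C(C)(C)C)[C@H](C(=C)CO)[C@H](OC(=O)/C(C)=C\C)C[C@](C)(OCc2ccc(OC)cc2)[C@H]1O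
F6 | step 26 | (1S,4Z,6S,7R,8R,10S)-6-(tert-butyldimethylsilyloxy)-1-hydroxy-10-(4-methoxybenzyloxy)-3,12-dioxogermacra-4,11(13)-dien-8-yl angelate | C1C(=O)/C(C)=C\[C@H](O[Si](C)(C)C(C)(C)C)[C@H](C(=C)C=O)[C@H](OC(=O)/C(C)=C\C)C[C@](C)(OCc2ccc(OC)cc2)[C@H]1O
F7 | step 26 | (1S,4Z,6S,7R,8R,10S)-8-angeloyloxy-6-(tert-butyldimethylsilyloxy)-1-hydroxy-10-(4-methoxybenzyloxy)-3-oxogermacra-4,11(13)-dien-12-oic acid | C1C(=O)/C(C)=C\[C@H](O[Si](C)(C)C(C)(C)C)[C@H](C(=C)C(=O)O)[C@H](OC(=O)/C(C)=C\C)C[C@](C)(OCc2ccc(OC)cc2)[C@H]1O
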